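## Retrosynthetic overview

1. Target 28 is cut at C11–C12 (polyprenyl numbering, C1 = ring CH2 next to the ring CH=): Negishi coupling of the ring-bearing (Z)-vinyl iodide 26 with the zinc reagent of keto iodide 14.
2. The only ring (the cyclohexene) is closed in step 11 by a biomimetic 1,6 (tail-to-head) cation–olefin cyclisation of the acyclic (2Z,6E)-farnesyl-type binaphthyl ether 23, which carries a chiral leaving group. Loss of a methyl proton from the bisabolyl cation gives the exo-methylene, and the ring stereocentre is set here.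
3. Ether 23 comes from neryl acetate 15 by a singlet-oxygen ene reaction, a Claisen rearrangement (C8–C9 bond, 6E olefin), a Stork–Zhao iodo-olefination (10Z vinyl iodide) and a Mitsunobu reaction with binaphthol.
4. Keto iodide 14 comes from an iron-catalysed acylation that joins the (R)-citronellyl unit (C12–C17) to the (2R,6S)-2,6,10-trimethylundecanoyl unit (C18–C28, made by copper-catalysed coupling of 1 with 2); ozonolysis then frees C12.

Assumptions: which hand of binaphthol gives the (R) ring carbon is to be established on a neryl model run; (3S)-1-bromo-3,7-dimethyloctane is taken as a catalogue compound.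

## Route

Step 1
Reactants: 1 (3S)-1-bromo-3,7-dimethyloctane; 2 (2S)-3-bromo-2-methylpropan-1-ol
Product: 5 (2R,6S)-2,6,10-trimethylundecan-1-ol, via Grignard reagent 3 (not isolated), via chloromagnesium alkoxide 4 (not isolated)
Conditions: 1, Mg, THF, 45 °C; 2, MeMgCl (1.0 equiv), THF, −30 °C; combine, Li2CuCl4 (3 mol%), −30 → 0 °C; aq. NH4Cl
Reagents that add atoms: none
Why: Kochi-type copper-catalysed alkyl–alkyl Grignard cross-coupling displaces the primary bromide of the alkoxide-masked bromohydrin, and both stereocentres come unchanged from the two chiral starting materials because neither sits at a reacting carbon.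

Step 2
Reactants: 5 (2R,6S)-2,6,10-trimethylundecan-1-ol
Product: 7 (2R,6S)-2,6,10-trimethylundecanoic acid, via aldehyde 6 (not isolated)
Conditions: TEMPO (7 mol%), NaOCl (2 mol%), NaClO2 (2 equiv), MeCN/pH 6.7 phosphate buffer, 35 °C
Reagents that add atoms: sodium chlorite, [Na+].[O-]Cl=O
Why: TEMPO-catalysed alcohol oxidation coupled to a Pinnick-type chlorite oxidation takes the primary alcohol through the aldehyde to the acid at near-neutral pH, so the α-methyl stereocentre does not epimerise.

Step 3
Reactants: 7 (2R,6S)-2,6,10-trimethylundecanoic acid; 8 (6R)-8-bromo-2,6-dimethyloct-2-ene ((R)-citronellyl bromide)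
Product: 11 (6R,10R,14S)-2,6,10,14,18-pentamethylnonadec-2-en-9-one, via acid chloride 9 (not isolated), via citronellyl Grignard reagent 10 (not isolated)
Conditions: 7, (COCl)2, DMF (cat.), CH2Cl2, 0 °C → rt, evaporate; 8, Mg, THF; then Fe(acac)3 (3 mol%), THF, −78 °C, 15 min
Reagents that add atoms: none
Why: Iron-catalysed acylation of a Grignard reagent by an acid chloride is much faster at −78 °C than addition to the ketone formed or enolisation, so the ketone is obtained without over-addition and with the α-stereocentre intact, while the third methyl stereocentre comes from (R)-citronellyl bromide.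

Step 4
Reactants: 11 (6R,10R,14S)-2,6,10,14,18-pentamethylnonadec-2-en-9-one
Product: 13 (4R,8R,12S)-1-hydroxy-4,8,12,16-tetramethylheptadecan-7-one, via keto aldehyde 12 (not isolated)
Conditions: O3, CH2Cl2, −78 °C; PPh3, −78 °C → rt; then NaBH(OAc)3, AcOH, rt
Reagents that add atoms: ozone, [O-][O+]=O
Why: Ozonolysis cleaves the only olefin, reductive work-up gives the aldehyde, and NaBH(OAc)3 reduces an aldehyde but not a ketone, so the primary alcohol is formed with the ketone and all three stereocentres untouched.

Step 5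
Reactants: 13 (4R,8R,12S)-1-hydroxy-4,8,12,16-tetramethylheptadecan-7-one
Product: 14 (4S,8R,12S)-1-iodo-4,8,12,16-tetramethylheptadecan-7-one
Conditions: PPh3, I2, imidazole, CH2Cl2, 0 °C → rt
Reagents that add atoms: iodine, II
Why: Appel-type iodination (Garegg–Samuelsson conditions) converts the primary alcohol into the iodide under neutral conditions that leave the enolisable ketone alone; the C-4 descriptor changes only because iodine changes the CIP priorities.

Step 6
Reactants: 15 (2Z)-3,7-dimethylocta-2,6-dien-1-yl acetate (neryl acetate)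
Product: 17 (2Z)-6-hydroxy-3,7-dimethylocta-2,7-dien-1-yl acetate (racemic at C-6), via allylic hydroperoxide 16 (not isolated)
Conditions: O2, tetraphenylporphyrin (cat.), visible light, CH2Cl2, 0 °C; then PPh3, 0 °C → rt; chromatography
Reagents that add atoms: dioxygen, O=O
Why: Schenck ene reaction of singlet oxygen occurs at the electron-rich 6,7-olefin (the allylic acetate olefin is deactivated) and hydrogen abstraction from the cis methyl gives the secondary allylic hydroperoxide, reduced in the flask; about half the material is the tertiary regioisomer, removed by chromatography, and the new carbinol centre is racemic but is destroyed in step 7.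

Step 7
Reactants: 17 (2Z)-6-hydroxy-3,7-dimethylocta-2,7-dien-1-yl acetate
Product: 19 (2Z,6E)-3,7-dimethyl-10-oxodeca-2,6-dien-1-yl acetate, via allyl vinyl ether 18 (not isolated)
Conditions: butyl vinyl ether (excess), Pd(OCOCF3)2 (0.5 mol%), 4,7-diphenyl-1,10-phenanthroline, Et3N, 75 °C; then toluene, 130 °C (sealed tube)
Reagents that add atoms: butyl vinyl ether, C=COCCCC
Why: Transfer vinylation followed by aliphatic Claisen rearrangement through a chair transition state with the chain equatorial builds the C8–C9 bond and the (6E)-trisubstituted olefin and delivers the two-carbon aldehyde.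

Step 8
Reactants: 19 (2Z,6E)-3,7-dimethyl-10-oxodeca-2,6-dien-1-yl acetate
Product: 20 (2Z,6E,10Z)-11-iodo-3,7-dimethyldodeca-2,6,10-trien-1-yl acetate
Conditions: EtPPh3I, n-BuLi, THF, 0 °C → rt; I2, −78 °C; NaN(SiMe3)2, −78 → −20 °C; then 19, −78 °C → rt
Reagents that add atoms: ethyltriphenylphosphonium iodide, CC[P+](c1ccccc1)(c1ccccc1)c1ccccc1.[I-]; iodine, II
Why: Stork–Zhao Wittig olefination with the α-iodoethylidene ylide gives the (Z)-2-iodoalkene under kinetic control, with iodine cis to the chain, which is the geometry the later coupling carries into the 10Z olefin of the target.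

Step 9
Reactants: 20 (2Z,6E,10Z)-11-iodo-3,7-dimethyldodeca-2,6,10-trien-1-yl acetate
Product: 21 (2Z,6E,10Z)-11-iodo-3,7-dimethyldodeca-2,6,10-trien-1-ol
Conditions: K2CO3 (0.2 equiv), MeOH, 0 °C → rt
Reagents that add atoms: none
Why: Base-catalysed transesterification (Zemplén-type methanolysis) removes the acetate without touching the vinyl iodide or the olefin geometries.

Step 10
Reactants: 21 (2Z,6E,10Z)-11-iodo-3,7-dimethyldodeca-2,6,10-trien-1-ol; 22 1,1'-bi-2-naphthol (the enantiomer giving (4R)-26 in step 11)
Product: 23 2'-{[(2Z,6E,10Z)-11-iodo-3,7-dimethyldodeca-2,6,10-trien-1-yl]oxy}-1,1'-binaphthalen-2-ol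
Conditions: 22 (3 equiv), PPh3, DIAD, THF, 0 °C → rt
Reagents that add atoms: none
Why: Mitsunobu etherification is a direct SN2 displacement at the primary allylic carbon by the naphthol, so the 2Z geometry and the binaphthyl axis are retained, and the excess of diol (recovered) ensures the mono-ether.

Step 11
Reactants: 23 2'-{[(2Z,6E,10Z)-11-iodo-3,7-dimethyldodeca-2,6,10-trien-1-yl]oxy}-1,1'-binaphthalen-2-ol
Product: 26 (4R)-4-[(5Z)-6-iodohepta-1,5-dien-2-yl]-1-methylcyclohex-1-ene, via aluminium naphthoxide 24 (not isolated), via bisabolyl-type cation 25 (not isolated)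
Conditions: i-Bu2Al(OAr) (3 equiv, from i-Bu3Al + ArOH; ArOH = 2,6-di-tert-butyl-4-methylphenol), CH2Cl2/pentane (CFCl3 in the parent case), −100 → −78 °C; 1 M HCl work-up, 22 recovered
Reagents that add atoms: none
Why: Biomimetic tail-to-head cation–olefin cyclisation of the chiral-leaving-group type (the known conversion of neryl and (2Z,6E)-farnesyl binaphthyl ethers into limonene and β-bisabolene): the aluminium naphthoxide chelates and ionises the allylic ether, the (2Z)-allyl cation is captured 1,6 by the 6,7-olefin on the face left open by the tightly paired chiral binaphthoxide aluminate, which sets the ring stereocentre as R, and the bulky aluminate then removes a methyl proton from the tertiary cation to give the exo-methylene.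

Step 12
Reactants: 14 (4S,8R,12S)-1-iodo-4,8,12,16-tetramethylheptadecan-7-one; 26 (4R)-4-[(5Z)-6-iodohepta-1,5-dien-2-yl]-1-methylcyclohex-1-ene
Product: 28 (6S,10R,14R,18Z)-2,6,10,14,18-pentamethyl-22-[(1R)-4-methylcyclohex-3-en-1-yl]tricosa-18,22-dien-11-one, via alkylzinc iodide 27 (not isolated)
Conditions: 14 (1.4 equiv), Zn dust (activated with BrCH2CH2Br/TMSCl), LiCl, THF, 40 °C; then 26, PdCl2(dppf) (5 mol%), THF/NMP, 40 °C
Reagents that add atoms: none
Why: Direct zinc insertion gives a primary alkylzinc iodide that tolerates the ketone, and the Negishi sp3–sp2 cross-coupling proceeds with retention at the vinyl iodide, so the 18Z olefin and all four stereocentres arrive unchanged in the target.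

## Compound list

1 | (3S)-1-bromo-3,7-dimethyloctane | BrCC[C@@H](C)CCCC(C)C | starting material
2 | (2S)-3-bromo-2-methylpropan-1-ol | OC[C@H](C)CBr | starting material
3 | [(3S)-3,7-dimethyloctyl]magnesium bromide | Br[Mg]CC[C@@H](C)CCCC(C)C | intermediate (not isolated)
4 | chloromagnesium (2S)-3-bromo-2-methylpropan-1-olate | Cl[Mg]OC[C@H](C)CBr | intermediate (not isolated)
5 | (2R,6S)-2,6,10-trimethylundecan-1-ol | OC[C@H](C)CCC[C@@H](C)CCCC(C)C | intermediate
6 | (2R,6S)-2,6,10-trimethylundecanal | O=C[C@H](C)CCC[C@@H](C)CCCC(C)C | intermediate (not isolated)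
7 | (2R,6S)-2,6,10-trimethylundecanoic acid | OC(=O)[C@H](C)CCC[C@@H](C)CCCC(C)C | intermediate
8 | (6R)-8-bromo-2,6-dimethyloct-2-ene ((R)-citronellyl bromide) | CC(C)=CCC[C@@H](C)CCBr | starting material
9 | (2R,6S)-2,6,10-trimethylundecanoyl chloride | ClC(=O)[C@H](C)CCC[C@@H](C)CCCC(C)C | intermediate (not isolated)
10 | [(3R)-3,7-dimethyloct-6-en-1-yl]magnesium bromide | CC(C)=CCC[C@@H](C)CC[Mg]Br | intermediate (not isolated)
11 | (6R,10R,14S)-2,6,10,14,18-pentamethylnonadec-2-en-9-one | CC(C)=CCC[C@@H](C)CCC(=O)[C@H](C)CCC[C@@H](C)CCCC(C)C | intermediate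
12 | (4R,8R,12S)-4,8,12,16-tetramethyl-7-oxoheptadecanal | O=CCC[C@@H](C)CCC(=O)[C@H](C)CCC[C@@H](C)CCCC(C)C | intermediate (not isolated)
13 | (4R,8R,12S)-1-hydroxy-4,8,12,16-tetramethylheptadecan-7-one | OCCC[C@@H](C)CCC(=O)[C@H](C)CCC[C@@H](C)CCCC(C)C | intermediate
14 | (4S,8R,12S)-1-iodo-4,8,12,16-tetramethylheptadecan-7-one | ICCC[C@@H](C)CCC(=O)[C@H](C)CCC[C@@H](C)CCCC(C)C | intermediate
15 | (2Z)-3,7-dimethylocta-2,6-dien-1-yl acetate (neryl acetate) | CC(C)=CCC/C(C)=C\COC(C)=O | starting material
16 | (2Z)-6-hydroperoxy-3,7-dimethylocta-2,7-dien-1-yl acetate (racemic) | C=C(C)C(OO)CC/C(C)=C\COC(C)=O | intermediate (not isolated)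
17 | (2Z)-6-hydroxy-3,7-dimethylocta-2,7-dien-1-yl acetate (racemic) | C=C(C)C(O)CC/C(C)=C\COC(C)=O | intermediate
18 | (2Z)-6-(ethenyloxy)-3,7-dimethylocta-2,7-dien-1-yl acetate (racemic) | C=COC(CC/C(C)=C\COC(C)=O)C(C)=C | intermediate (not isolated)
19 | (2Z,6E)-3,7-dimethyl-10-oxodeca-2,6-dien-1-yl acetate | O=CCC/C(C)=C/CC/C(C)=C\COC(C)=O | intermediate
20 | (2Z,6E,10Z)-11-iodo-3,7-dimethyldodeca-2,6,10-trien-1-yl acetate | C/C(I)=C/CC/C(C)=C/CC/C(C)=C\COC(C)=O | intermediate
21 | (2Z,6E,10Z)-11-iodo-3,7-dimethyldodeca-2,6,10-trien-1-ol | C/C(I)=C/CC/C(C)=C/CC/C(C)=C\CO | intermediate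
22 | 1,1'-bi-2-naphthol (one enantiomer; the SMILES cannot carry the axial descriptor) | Oc1ccc2ccccc2c1-c1c(O)ccc2ccccc12 | starting material
23 | 2'-{[(2Z,6E,10Z)-11-iodo-3,7-dimethyldodeca-2,6,10-trien-1-yl]oxy}-1,1'-binaphthalen-2-ol | C/C(I)=C/CC/C(C)=C/CC/C(C)=C\COc1ccc2ccccc2c1-c1c(O)ccc2ccccc12 | intermediate
24 | isobutyl(2,6-di-tert-butyl-4-methylphenoxy)aluminium naphthoxide of 23 (Al–O bond at the free naphthol oxygen) | CC(C)C[Al](Oc1c(C(C)(C)C)cc(C)cc1C(C)(C)C)Oc1ccc2ccccc2c1-c1c(OC/C=C(/C)CC/C=C(\C)CC/C=C(/C)I)ccc2ccccc12 | intermediate (not isolated)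
25 | (5Z)-6-iodo-2-[(1R)-4-methylcyclohex-3-en-1-yl]hept-5-en-2-ylium (bisabolyl-type tertiary cation, paired with the binaphthoxide aluminate) | C[C+](CC/C=C(/C)I)[C@H]1CC=C(C)CC1 | intermediate (not isolated)
26 | (4R)-4-[(5Z)-6-iodohepta-1,5-dien-2-yl]-1-methylcyclohex-1-ene | C=C(CC/C=C(/C)I)[C@H]1CC=C(C)CC1 | intermediate
27 | [(4S,8R,12S)-4,8,12,16-tetramethyl-7-oxoheptadecyl]zinc iodide | I[Zn]CCC[C@@H](C)CCC(=O)[C@H](C)CCC[C@@H](C)CCCC(C)C | intermediate (not isolated)
28 | (6S,10R,14R,18Z)-2,6,10,14,18-pentamethyl-22-[(1R)-4-methylcyclohex-3-en-1-yl]tricosa-18,22-dien-11-one | C=C(CC/C=C(/C)CCC[C@@H](C)CCC(=O)[C@H](C)CCC[C@@H](C)CCCC(C)C)[C@H]1CC=C(C)CC1 | target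

## Step count

Total: 12 steps. Longest linear sequence: 7 steps (steps 6–12 from neryl acetate); the tail branch is 6 steps (steps 1–5 and 12).

## Steps most likely to fail, with fallbacks

Step 11 (key cyclisation). The induction known for this reaction type is only about 75–80% ee, and endocyclic olefin isomers can accompany the exo-methylene product. Olefin isomers would be removed on AgNO3-impregnated silica, and 26 would be brought to a single enantiomer by preparative HPLC on a chiral phase before step 12. If selectivity is too low to rescue this way, the fallback sets out from 21 and returns at 26. Alcohol 21 is converted (MsCl, LiCl, 2,4,6-collidine, DMF, 0 °C) into (2Z,6E,10Z)-1-chloro-11-iodo-3,7-dimethyldodeca-2,6,10-triene F1. F1 is then ionised under anion-binding catalysis by a chiral bis-urea hydrogen-bond donor in a non-polar solvent at low temperature over an insoluble base. The ring closure is the same olefin-assisted ionisation, but the face is chosen catalytically by the urea-bound chloride counter-ion instead of a stoichiometric leaving group, and loss of HCl gives 26. This variant has less precedent for this substitution pattern than the main step.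

Step 8 (Stork–Zhao olefination). Yields are typically moderate (40–55%) with Z:E around 10:1, and the ylide is used in the presence of an ester. The fallback sets out from 19 and returns at 20. Aldehyde 19 is converted with CBr4/PPh3 (CH2Cl2, 0 °C) into (2Z,6E)-11,11-dibromo-3,7-dimethylundeca-2,6,10-trien-1-yl acetate F2. Palladium-catalysed trans-selective mono-methylation (MeZnCl, PdCl2(DPEphos), THF, 0 °C) replaces the bromine trans to the chain and gives (2Z,6E,10Z)-11-bromo-3,7-dimethyldodeca-2,6,10-trien-1-yl acetate F3. Copper-catalysed halogen exchange with retention (CuI, NaI, N,N'-dimethylethane-1,2-diamine, dioxane, 100 °C) then gives 20. The allylic acetate is a possible liability in the palladium step and would need checking.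

Step 12 (Negishi coupling with a ketone-bearing zinc reagent). Zinc insertion or transmetallation may be slowed by the ketone, and both partners are valuable. The fallback changes the order of bond formation so that the ketone is made last; it sets out from 8 and 26 and returns at 28. Bromide 8 is ozonised with NaBH4 work-up to (4R)-6-bromo-4-methylhexan-1-ol F4, which is iodinated (PPh3, I2, imidazole) to (3R)-1-bromo-6-iodo-3-methylhexane F5. Zinc dust without LiCl inserts only into the C–I bond to give [(4R)-6-bromo-4-methylhexyl]zinc iodide F6. F6 is coupled with 26 (PdCl2(dppf)) to (4R)-4-[(5Z,10R)-12-bromo-6,10-dimethyldodeca-1,5-dien-2-yl]-1-methylcyclohex-1-ene F7. Its Grignard reagent, {(3R,7Z)-3,7-dimethyl-11-[(1R)-4-methylcyclohex-3-en-1-yl]dodeca-7,11-dien-1-yl}magnesium bromide F8, is acylated with acid chloride 9 under Fe(acac)3 catalysis at −78 °C to give 28.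

## Further compounds

F1 | step 11 | (2Z,6E,10Z)-1-chloro-11-iodo-3,7-dimethyldodeca-2,6,10-triene | C/C(I)=C/CC/C(C)=C/CC/C(C)=C\CCl
F2 | step 8 | (2Z,6E)-11,11-dibromo-3,7-dimethylundeca-2,6,10-trien-1-yl acetate | BrC(Br)=CCC/C(C)=C/CC/C(C)=C\COC(C)=O
F3 | step 8 | (2Z,6E,10Z)-11-bromo-3,7-dimethyldodeca-2,6,10-trien-1-yl acetate | C/C(Br)=C/CC/C(C)=C/CC/C(C)=C\COC(C)=O
F4 | step 12 | (4R)-6-bromo-4-methylhexan-1-ol | OCCC[C@@H](C)CCBr
F5 | step 12 | (3R)-1-bromo-6-iodo-3-methylhexane | ICCC[C@@H](C)CCBr
F6 | step 12 | [(4R)-6-bromo-4-methylhexyl]zinc iodide | I[Zn]CCC[C@@H](C)CCBr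
F7 | step 12 | (4R)-4-[(5Z,10R)-12-bromo-6,10-dimethyldodeca-1,5-dien-2-yl]-1-methylcyclohex-1-ene | C=C(CC/C=C(/C)CCC[C@@H](C)CCBr)[C@H]1CC=C(C)CC1
F8 | step 12 | {(3R,7Z)-3,7-dimethyl-11-[(1R)-4-methylcyclohex-3-en-1-yl]dodeca-7,11-dien-1-yl}magnesium bromide | C=C(CC/C=C(/C)CCC[C@@H](C)CC[Mg]Br)[C@H]1CC=C(C)CC1
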